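**Assumption:** the target has no stereocentre and is achiral, so "single enantiomer" needs no stereocontrol. Heneicosanoic acid and 2-phenylethanol are both taken as commercially available.

**Retrosynthetic overview**
- The only strategic bond is the acyl C–O bond of the ester.
- Cutting it gives heneicosanoic acid (the intact C21 chain) and 2-phenylethanol.
- No ring is formed, because the benzene ring is bought as part of 2-phenylethanol.
- No protecting groups or redox changes are needed, so the synthesis is a single condensation.

**Route**

Step 1
Reactants: 1 heneicosanoic acid; 2 2-phenylethanol
Product: 3 2-phenylethyl heneicosanoate
Conditions: 2 (1.2 equiv), p-TsOH·H2O (5 mol %), toluene, reflux, Dean–Stark, 8 h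
Reagents that add atoms: none
Why: This Fischer–Speier esterification (acid-catalysed acyl substitution) joins an unhindered primary alcohol to an unbranched saturated acid and is driven to completion by azeotropic removal of water, while neither partner has another reactive group and no stereocentre is created.

**Compound list**
1 | heneicosanoic acid | CCCCCCCCCCCCCCCCCCCCC(=O)O | starting material
2 | 2-phenylethanol | OCCc1ccccc1 | starting material
3 | 2-phenylethyl heneicosanoate | CCCCCCCCCCCCCCCCCCCCC(=O)OCCc1ccccc1 | target

**Total step count:** 1
**Longest linear sequence:** 1

**Steps most likely to fail**
The route has only one step, so only step 1 can be ranked.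

Step 1 carries three risks:
- The esterification is an equilibrium, and on a small scale the water removal may be incomplete.
- Leftover 1 gives soapy emulsions in a basic wash.
- Hot acid can convert a little of 2 into its symmetrical ether.

The fallback forms the other C–O bond of the ester, the alkyl–oxygen bond instead of the acyl–oxygen bond, and it is irreversible and free of acid. It sets out from 1, which is deprotonated with Cs2CO3 (1.0 equiv) in DMF at room temperature to give caesium heneicosanoate F1. This carboxylate is then alkylated in the same flask by SN2 displacement on commercial (2-bromoethyl)benzene (BrCCc1ccccc1, 1.3 equiv, 50 °C). That alkylation comes back to the route at 3, and compound 2 is not needed.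

**Further compounds**
F1 | step 1 | caesium heneicosanoate | CCCCCCCCCCCCCCCCCCCCC(=O)[O-].[Cs+]
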